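The earlier runs and the new flask come from a simulation from invented constants, and the scatter is random.

The amounts in the three set-ups were equal and the vessels differed, so I needed to know how much of the L each vessel had turned into D by the end and how much sat in J.

| flask | L | G | remark | time |
|---|---|---|---|---|
| red | 0.50 M | 0.025 M | run made earlier |  |
| amber | 0.50 M | 0.017 M | run made earlier |  |
| ochre | 0.50 M | 0.038 M | run made earlier |  |
| teal | 0.25 M | 0.025 M | run made earlier |  |
| autumn | 0.50 M | 0.0250 M | a closed flask charged with all of it at once and left for 80 min | 80 min |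
| winter | 0.50 M | 0.0250 M | one stirred flow tank at steady state, fed with the mixture as stated, mean residence time 80 min |  |
| summer | 0.50 M (fed, over 64.0 min) | 0.0250 M | all but L at the start; L goes in evenly over 64.0 min, the run ends at 80 min | 80 min |

| run | time / min | D / % | J / % |
|---|---|---|---|
| red | 12.0 | 8.1 | 24.7 |
| red | 25.0 | 17.2 | 19.4 |
| red | 30.0 | 21.5 | 16.1 |
| red | 50.0 | 32.6 | 11.2 |
| red | 60.0 | 36.2 | 7.7 |
| red | 80.0 | 46.3 | 8.1 |
| amber | 6.00 | 5.2 | 28.4 |
| amber | 10.0 | 7.1 | 25.2 |
| amber | 15.0 | 12.7 | 22.6 |
| amber | 25.0 | 19.5 | 18.3 |
| amber | 30.0 | 20.4 | 17.3 |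
| amber | 50.0 | 33.1 | 13.0 |
| amber | 80.0 | 46.0 | 6.0 |
| ochre | 12.0 | 9.1 | 23.7 |
| ochre | 25.0 | 16.8 | 15.5 |
| ochre | 30.0 | 21.1 | 13.8 |
| ochre | 50.0 | 32.2 | 10.1 |
| ochre | 60.0 | 36.6 | 9.8 |
| ochre | 80.0 | 44.6 | 9.0 |
| teal | 15.0 | 13.8 | 14.0 |
| teal | 30.0 | 22.8 | 10.4 |
| teal | 50.0 | 35.0 | 6.0 |
| teal | 60.0 | 38.5 | 6.2 |
| teal | 80.0 | 48.9 | 2.8 |

(scatter of a reading: 1 percentage point)

- percentages count the L that a species holds: one J counts as two
- the stated concentrations are those of everything mixed, before any reaction; amounts are the same in each set-up
- the feed brings no volume worth counting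
- the earlier runs were made in a closed, stirred flask
- a reading or a percentage of D counts all its forms, free or not

* the set-up with the highest share of D in all that became D or J, at the outlet or at the end ("none" if the first two lie within 2 percentage points) (autumn / winter / summer / none)
* share of D in all that became D or J, at the outlet or at the end, autumn
* share of D in all that became D or J, at the outlet or at the end, winter
* share of D in all that became D or J, at the outlet or at the end, summer

I called the rest whatever the readings showed as neither D nor J, and first tested whether J followed its square: at 50.0 min the red run gave a ratio of 0.355 L mol⁻¹, and the teal run, with half the L, gave 0.345 L mol⁻¹. So I carried their mean, 0.350 L mol⁻¹, as the pairing constant, the concentration of J over the square of the concentration of the rest, a pre-equilibrium as read from the readings.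

Next, D in the red run climbed between 12.0 min and 80.0 min at 0.00772 min⁻¹ of everything not yet D. At that rate I reckoned 53.9% not yet D at the end of the closed autumn flask, 61.8% at the outlet of the winter tank, and 69.8% at the end of summer, filling and then standing. Splitting each of these into rest and J by the pairing constant gave shares of D of 85.9%, 80.0% and 72.0%, so I committed to autumn. The weak link was that rate, taken from one run, so I read it again from the teal run, which ended with less J: it gave 0.00787 min⁻¹, which leaves 69.3% not yet D in summer and a share of 72.6%.

The forecast named autumn, with 85.5%, 79.5% and 71%, holding that “Selectivity therefore depends mainly on how far the run has progressed”.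

The flask gave autumn as best, with 86.9%, 79.6% and 72.0%.

    L → D (k = 2.05 × 10⁻⁴ s⁻¹)
    2 L ⇌ J (K = 0.686 L mol⁻¹, k = 0.00546 L mol⁻¹ s⁻¹)
    L + G → X (k = 0.0276 L mol⁻¹ s⁻¹)
    L + D ⇌ Q, settled at all times (K = 2.21 L mol⁻¹)

At the end of the summer run the exchange between L and J, by that step alone and both ways together, had a relaxation half-life of 0.925 min, shorter than the 80 min of the run. The pairing constant, applied to the D that summer held at the end, 31.5%, gave J of 11.4% against 12.2%, and on the same flask charged with 0.20 M of L, which ended with 32.6% of D, it gave 5.38% against 5.57%, in a flask whose share of D stood at 85.4%.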